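**Plan**

- Numbering follows the benzofuranone: O1, C2 (aryl), C3 (methyl), C3a (allyl), C4, C5 (OMe), C6 (C=O), C7=C7a. Ring A is the dihydrofuran, ring B the cyclohexenone.
- Retrosynthetic cuts, in order: C5–OMe and the aryl 4-O–Me; O1–C2 of ring A; C3a–allyl; C3–CH3; C3a–C3.
- Enabling feature: C2 is a benzylic CH2 para to a phenol flanked by two methoxy groups, and it lies five atoms from the enol oxygen on C7a of a ring-B 1,3-dione. Oxidizing the phenol therefore turns C2 into an electrophile without any earlier functional group at C2.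
- Forward: an arylacetaldehyde is condensed onto C6 of 3-ethoxycyclohex-2-enone (the future C3a), methyl and then allyl are added, ring B is unmasked as the dione, ring A closes by quinone methide capture, and C5 is oxygenated last.
- Stereochemistry: C3 from a copper-catalysed enantioselective methyl addition; C3a from a palladium-catalysed enantioselective decarboxylative allylation; C2 from C3 (trans) during ring closure; C5 from C3a (reagent anti to the axial allyl).

Key step: step 8

Assumption: the ligand antipodes named in steps 5 and 6 are assigned by analogy with simpler enones and with 2-alkylcyclohexanone enol carbonates; the product descriptors state what is required, and the mirror-image ligand would be used if a first run showed the opposite sense.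

**Route**

Step 1
Reactants: 1 4-allyl-2,6-dimethoxyphenol
Product: 2 (4-allyl-2,6-dimethoxyphenoxy)triisopropylsilane
Conditions: iPr3SiCl, imidazole, DMF, rt
Reagents that add atoms: chlorotri(propan-2-yl)silane, CC(C)[Si](Cl)(C(C)C)C(C)C
Why: Imidazole-promoted O-silylation masks the acidic phenol for the enolate, Grignard and palladium steps, and the bulky silyl ether is later removed by fluoride.

Step 2
Reactants: 2 (4-allyl-2,6-dimethoxyphenoxy)triisopropylsilane
Product: 4 2-[3,5-dimethoxy-4-(triisopropylsilyloxy)phenyl]acetaldehyde, via secondary ozonide 3 (not isolated)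
Conditions: O3, CH2Cl2, −78 °C; then PPh3, −78 °C to rt
Reagents that add atoms: ozone, [O-][O+]=O
Why: Ozonolysis with reductive work-up cleaves the terminal alkene, which reacts far faster than the arene at −78 °C, and the enolizable aldehyde is used crude to limit self-condensation.

Step 3
Reactants: 5 3-ethoxycyclohex-2-en-1-one; 4 2-[3,5-dimethoxy-4-(triisopropylsilyloxy)phenyl]acetaldehyde
Product: 7 3-ethoxy-6-{1-hydroxy-2-[3,5-dimethoxy-4-(triisopropylsilyloxy)phenyl]ethyl}cyclohex-2-en-1-one (diastereomer mixture), via lithium dienolate 6 (not isolated)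
Conditions: LiN(iPr)2, THF, −78 °C; then 4, −78 °C; AcOH quench
Reagents that add atoms: none
Why: Directed aldol addition of the kinetic α′-enolate of the vinylogous ester (C6) should outrun enolization of the aldehyde at −78 °C, and both new stereocentres are erased in the next step.

Step 4
Reactants: 7 3-ethoxy-6-{1-hydroxy-2-[3,5-dimethoxy-4-(triisopropylsilyloxy)phenyl]ethyl}cyclohex-2-en-1-one
Product: 9 (6E)-3-ethoxy-6-{2-[3,5-dimethoxy-4-(triisopropylsilyloxy)phenyl]ethylidene}cyclohex-2-en-1-one, via mesylate 8 (not isolated)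
Conditions: MsCl, Et3N, CH2Cl2, −20 °C; then DBU, −20 to 0 °C
Reagents that add atoms: none
Why: Mesylation followed by E1cB elimination through the C6 enolate completes the aldol condensation and should give the E enone, because the arylmethyl group avoids the carbonyl; cold, brief base contact keeps the double bond from migrating.

Step 5
Reactants: 9 (6E)-3-ethoxy-6-{2-[3,5-dimethoxy-4-(triisopropylsilyloxy)phenyl]ethylidene}cyclohex-2-en-1-one; 10 allyl chloroformate
Product: 12 allyl 4-ethoxy-2-{(2R)-1-[3,5-dimethoxy-4-(triisopropylsilyloxy)phenyl]propan-2-yl}cyclohexa-1,3-dien-1-yl carbonate, via bromomagnesium enolate 11 (not isolated)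
Conditions: MeMgBr, CuBr·SMe2 (5 mol%), (R)-1-[(S)-2-(diphenylphosphino)ferrocenyl]ethyldicyclohexylphosphine (6 mol%), t-BuOMe, −78 °C; then 10, −78 to 0 °C; filtration through Et3N-deactivated silica
Reagents that add atoms: methylmagnesium bromide, C[Mg]Br
Why: Copper-catalysed asymmetric conjugate addition of the Grignard reagent to the s-cis-locked enone should deliver methyl to the Re face of the alkylidene carbon under control of the ferrocenyl diphosphine, which sets C3 (R), and the regiodefined, fully substituted magnesium enolate is then O-acylated by the chloroformate because its carbon terminus is hindered.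

Step 6
Reactants: 12 allyl 4-ethoxy-2-{(2R)-1-[3,5-dimethoxy-4-(triisopropylsilyloxy)phenyl]propan-2-yl}cyclohexa-1,3-dien-1-yl carbonate
Product: 13 (6S)-6-allyl-3-ethoxy-6-{(2R)-1-[3,5-dimethoxy-4-(triisopropylsilyloxy)phenyl]propan-2-yl}cyclohex-2-en-1-one
Conditions: Pd2(dba)3 (2.5 mol%), (S)-t-BuPHOX (6 mol%), THF, 25 °C
Reagents that add atoms: none
Why: In this decarboxylative asymmetric allylic alkylation (Tsuji allylation) zerovalent palladium ionizes the allyl carbonate, CO2 is lost and the allyl–palladium enolate forms the C6–allyl bond on the face chosen by the PHOX ligand, which sets the quaternary centre (S); the small intrinsic bias of the side-chain centre (allylic strain, approach anti to the arylmethyl group) points the same way.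

Step 7
Reactants: 13 (6S)-6-allyl-3-ethoxy-6-{(2R)-1-[3,5-dimethoxy-4-(triisopropylsilyloxy)phenyl]propan-2-yl}cyclohex-2-en-1-one
Product: 15 (4S)-4-allyl-4-[(2R)-1-(4-hydroxy-3,5-dimethoxyphenyl)propan-2-yl]cyclohexane-1,3-dione, via free phenol 14 (not isolated)
Conditions: Bu4NF, THF, 0 °C; then 2 M aq. HCl, THF, rt
Reagents that add atoms: water, O
Why: Fluoride desilylation followed by acid hydrolysis of the vinylogous ester should unmask phenol and 1,3-dione without touching either stereocentre, since the quaternary carbon cannot enolize and the side-chain centre is not acidic.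

Step 8
Reactants: 15 (4S)-4-allyl-4-[(2R)-1-(4-hydroxy-3,5-dimethoxyphenyl)propan-2-yl]cyclohexane-1,3-dione
Product: 17 (2S,3S,3aS)-3a-allyl-2-(4-hydroxy-3,5-dimethoxyphenyl)-3-methyl-3,3a,4,5-tetrahydro-1-benzofuran-6(2H)-one, via p-quinone methide 16 (not isolated)
Conditions: Ag2O (2.5 equiv), CH2Cl2 (0.01 M), rt, dark
Reagents that add atoms: none
Why: Ag2O takes two electrons and two protons (phenolic O–H and benzylic C2–H) from the 4-alkyl-2,6-dimethoxyphenol and gives p-quinone methide 16, whose exocyclic carbon is C2. The enol oxygen on C7a then adds to C2 in a 5-exo-trig closure that forms O1–C2 and ring A, restores the arene and leaves ring B as a vinylogous ester; the closest known reaction is the Ag2O oxidation of 4-alkyl-2,6-dimethoxyphenols to quinone methides with intramolecular oxygen capture. C2 is the only new stereocentre and is controlled by C3: the enol should add to the quinone methide face that places the aryl group trans to the C3 methyl on the forming five-membered ring. The step needs O- over C-selectivity, since attack through C7 would give a bridged bicyclo[3.2.1]octanedione. The substrate secures this because O-closure keeps the conjugated vinylogous ester whereas C-closure gives a non-enolizable bridged diketone whose benzylic bond, para to the free phenol, can re-ionize under mild acid and drain to 17. High dilution suppresses intermolecular addition of the dione to the quinone methide.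

Step 9
Reactants: 17 (2S,3S,3aS)-3a-allyl-2-(4-hydroxy-3,5-dimethoxyphenyl)-3-methyl-3,3a,4,5-tetrahydro-1-benzofuran-6(2H)-one
Product: 18 (2S,3S,3aS)-3a-allyl-3-methyl-2-(3,4,5-trimethoxyphenyl)-3,3a,4,5-tetrahydro-1-benzofuran-6(2H)-one
Conditions: MeI, K2CO3, acetone, 50 °C
Reagents that add atoms: iodomethane, CI
Why: Williamson methylation of the phenol proceeds with a carbonate base that is too weak to enolize the vinylogous ester at C5.

Step 10
Reactants: 18 (2S,3S,3aS)-3a-allyl-3-methyl-2-(3,4,5-trimethoxyphenyl)-3,3a,4,5-tetrahydro-1-benzofuran-6(2H)-one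
Product: 20 (2S,3S,3aR,5R)-3a-allyl-5-hydroxy-3-methyl-2-(3,4,5-trimethoxyphenyl)-3,3a,4,5-tetrahydro-1-benzofuran-6(2H)-one, via potassium enolate 19 (not isolated)
Conditions: KN(SiMe3)2, THF, −78 °C; then 2-(phenylsulfonyl)-3-phenyloxaziridine, −78 °C; AcOH quench
Reagents that add atoms: 2-(phenylsulfonyl)-3-phenyloxaziridine, O=S(=O)(c1ccccc1)N1OC1c1ccccc1
Why: C5 is the only enolizable position, and electrophilic hydroxylation of the potassium enolate by the N-sulfonyloxaziridine should occur anti to the pseudoaxial allyl group on C3a, placing OH trans to allyl (5R), which is also the equatorial and more stable epimer.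

Step 11
Reactants: 20 (2S,3S,3aR,5R)-3a-allyl-5-hydroxy-3-methyl-2-(3,4,5-trimethoxyphenyl)-3,3a,4,5-tetrahydro-1-benzofuran-6(2H)-one
Product: 21 (2S,3S,3aR,5R)-3a-allyl-5-methoxy-3-methyl-2-(3,4,5-trimethoxyphenyl)-3,3a,4,5-tetrahydro-1-benzofuran-6(2H)-one (target)
Conditions: MeI, Ag2O, MeCN, 40 °C, dark
Reagents that add atoms: iodomethane, CI
Why: Purdie methylation etherifies the secondary α-hydroxyl under non-basic conditions, so C5 should not epimerize and no retro-aldol or ketol shift should intervene.

**Compound list**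

1 | 4-allyl-2,6-dimethoxyphenol | C=CCc1cc(OC)c(O)c(OC)c1 | starting material
2 | (4-allyl-2,6-dimethoxyphenoxy)triisopropylsilane | C=CCc1cc(OC)c(O[Si](C(C)C)(C(C)C)C(C)C)c(OC)c1 | intermediate
3 | 3-[3,5-dimethoxy-4-(triisopropylsilyloxy)benzyl]-1,2,4-trioxolane (secondary ozonide, racemic) | COc1cc(CC2OCOO2)cc(OC)c1O[Si](C(C)C)(C(C)C)C(C)C | intermediate
4 | 2-[3,5-dimethoxy-4-(triisopropylsilyloxy)phenyl]acetaldehyde | O=CCc1cc(OC)c(O[Si](C(C)C)(C(C)C)C(C)C)c(OC)c1 | intermediate
5 | 3-ethoxycyclohex-2-en-1-one | CCOC1=CC(=O)CCC1 | starting material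
6 | lithium 4-ethoxycyclohexa-1,3-dien-1-olate | [Li]OC1=CCCC(OCC)=C1 | intermediate
7 | 3-ethoxy-6-{1-hydroxy-2-[3,5-dimethoxy-4-(triisopropylsilyloxy)phenyl]ethyl}cyclohex-2-en-1-one (diastereomer mixture) | CCOC1=CC(=O)C(CC1)C(O)Cc1cc(OC)c(O[Si](C(C)C)(C(C)C)C(C)C)c(OC)c1 | intermediate
8 | methanesulfonate of 7 | CCOC1=CC(=O)C(CC1)C(OS(C)(=O)=O)Cc1cc(OC)c(O[Si](C(C)C)(C(C)C)C(C)C)c(OC)c1 | intermediate
9 | (6E)-3-ethoxy-6-{2-[3,5-dimethoxy-4-(triisopropylsilyloxy)phenyl]ethylidene}cyclohex-2-en-1-one | CCOC1=CC(=O)/C(CC1)=C/Cc1cc(OC)c(O[Si](C(C)C)(C(C)C)C(C)C)c(OC)c1 | intermediate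
10 | allyl chloroformate | C=CCOC(Cl)=O | starting material
11 | bromomagnesium 4-ethoxy-2-{(2R)-1-[3,5-dimethoxy-4-(triisopropylsilyloxy)phenyl]propan-2-yl}cyclohexa-1,3-dien-1-olate | CCOC1=CC(O[Mg]Br)=C(CC1)[C@H](C)Cc1cc(OC)c(O[Si](C(C)C)(C(C)C)C(C)C)c(OC)c1 | intermediate
12 | allyl 4-ethoxy-2-{(2R)-1-[3,5-dimethoxy-4-(triisopropylsilyloxy)phenyl]propan-2-yl}cyclohexa-1,3-dien-1-yl carbonate | C=CCOC(=O)OC1=C(CCC(OCC)=C1)[C@H](C)Cc1cc(OC)c(O[Si](C(C)C)(C(C)C)C(C)C)c(OC)c1 | intermediate
13 | (6S)-6-allyl-3-ethoxy-6-{(2R)-1-[3,5-dimethoxy-4-(triisopropylsilyloxy)phenyl]propan-2-yl}cyclohex-2-en-1-one | C=CC[C@@]1(CCC(OCC)=CC1=O)[C@H](C)Cc1cc(OC)c(O[Si](C(C)C)(C(C)C)C(C)C)c(OC)c1 | intermediate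
14 | (6S)-6-allyl-3-ethoxy-6-[(2R)-1-(4-hydroxy-3,5-dimethoxyphenyl)propan-2-yl]cyclohex-2-en-1-one | C=CC[C@@]1(CCC(OCC)=CC1=O)[C@H](C)Cc1cc(OC)c(O)c(OC)c1 | intermediate
15 | (4S)-4-allyl-4-[(2R)-1-(4-hydroxy-3,5-dimethoxyphenyl)propan-2-yl]cyclohexane-1,3-dione | C=CC[C@@]1(CCC(=O)CC1=O)[C@H](C)Cc1cc(OC)c(O)c(OC)c1 | intermediate
16 | p-quinone methide of 15: 4-alkylidene-2,6-dimethoxycyclohexa-2,5-dien-1-one with both stereocentres as in 15 | C=CC[C@@]1(CCC(=O)CC1=O)[C@H](C)C=C2C=C(OC)C(=O)C(OC)=C2 | intermediate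
17 | (2S,3S,3aS)-3a-allyl-2-(4-hydroxy-3,5-dimethoxyphenyl)-3-methyl-3,3a,4,5-tetrahydro-1-benzofuran-6(2H)-one | C=CC[C@]12CCC(=O)C=C1O[C@H](c1cc(OC)c(O)c(OC)c1)[C@H]2C | intermediate
18 | (2S,3S,3aS)-3a-allyl-3-methyl-2-(3,4,5-trimethoxyphenyl)-3,3a,4,5-tetrahydro-1-benzofuran-6(2H)-one | C=CC[C@]12CCC(=O)C=C1O[C@H](c1cc(OC)c(OC)c(OC)c1)[C@H]2C | intermediate
19 | potassium C5=C6 dienolate of 18 | C=CC[C@]12CC=C(O[K])C=C1O[C@H](c1cc(OC)c(OC)c(OC)c1)[C@H]2C | intermediate
20 | (2S,3S,3aR,5R)-3a-allyl-5-hydroxy-3-methyl-2-(3,4,5-trimethoxyphenyl)-3,3a,4,5-tetrahydro-1-benzofuran-6(2H)-one | C=CC[C@]12C[C@@H](O)C(=O)C=C1O[C@H](c1cc(OC)c(OC)c(OC)c1)[C@H]2C | intermediate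
21 | (2S,3S,3aR,5R)-3a-allyl-5-methoxy-3-methyl-2-(3,4,5-trimethoxyphenyl)-3,3a,4,5-tetrahydro-1-benzofuran-6(2H)-one | C=CC[C@]12C[C@@H](OC)C(=O)C=C1O[C@H](c1cc(OC)c(OC)c(OC)c1)[C@H]2C | target

**Step count**

Total steps: 11. Longest linear sequence: 11 steps from 1 (5 and 10 are commercial and enter at steps 3 and 5).

**Steps most likely to fail**

Step 5. What may go wrong: weak enantiofacial discrimination by the copper catalyst on the s-cis-locked, α-substituted enone, or γ-deprotonation of the doubly activated benzylic CH2 by the Grignard reagent, which lets the exocyclic double bond migrate. The fallback sets out from 9 and 10 and returns at 13. Me2CuLi in Et2O at −78 °C adds to 9 without a chiral ligand and should give the racemic lithium 4-ethoxy-2-{1-[3,5-dimethoxy-4-(triisopropylsilyloxy)phenyl]propan-2-yl}cyclohexa-1,3-dien-1-olate F1. Compound 10 converts it into the racemic allyl enol carbonate F2. The Pd2(dba)3/(S)-t-BuPHOX allylation of step 6 then fixes the quaternary centre as S in both antipodes of F2. The products are 13 and its side-chain epimer, (6S)-6-allyl-3-ethoxy-6-{(2S)-1-[3,5-dimethoxy-4-(triisopropylsilyloxy)phenyl]propan-2-yl}cyclohex-2-en-1-one F3, which are diastereomers and would be separated by chromatography. The side-chain centre is thus obtained by separation after a catalyst-controlled second centre, not by asymmetric induction, at the cost of half the material.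

Step 8. What may go wrong: oxidation of the silver dione enolate or C7-alkylation by it, intermolecular trapping, or tautomerization of the quinone methide to the 4-propenylphenol with loss of the C3 centre. The fallback sets out from 13 and returns at 17; it separates oxidation from ring closure. Bu4NF gives phenol 14, now isolated. Ag2O in CH2Cl2/MeOH oxidizes 14, at a stage where no enol is present, to the vinylogous-ester quinone methide F4. Methanol adds to F4 to give the benzylic methyl ether (6S)-6-allyl-3-ethoxy-6-[(2S)-1-(4-hydroxy-3,5-dimethoxyphenyl)-1-methoxypropan-2-yl]cyclohex-2-en-1-one F5 as a mixture at the benzylic carbon. Aqueous 1 M HCl in THF then hydrolyses the vinylogous ester and ionizes the benzylic ether para to the phenol, and the enol oxygen should close ring A to 17 under the same control by C3.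

Step 6. What may go wrong: erosion of diastereofacial control with the fully substituted, α-branched enolate (a mismatched pairing of ligand and side-chain centre), or protonation of the enolate instead of allylation. The fallback sets out from 9 and returns at 13. The conjugate addition of step 5 is run unchanged and the bromomagnesium enolate 11 is alkylated in the same flask with allyl iodide and DMPU at −40 to 0 °C (tandem conjugate addition–alkylation). Stereocontrol then rests on the substrate: allylic strain holds the side-chain C–H in the enolate plane and the electrophile approaches anti to the arylmethyl group, which leads to 13. The minor C6 epimer, (6R)-6-allyl-3-ethoxy-6-{(2R)-1-[3,5-dimethoxy-4-(triisopropylsilyloxy)phenyl]propan-2-yl}cyclohex-2-en-1-one F6, would be removed by chromatography.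

**Further compounds**

F1 | step 5 | lithium 4-ethoxy-2-{1-[3,5-dimethoxy-4-(triisopropylsilyloxy)phenyl]propan-2-yl}cyclohexa-1,3-dien-1-olate (racemic) | CCOC1=CC(O[Li])=C(CC1)C(C)Cc1cc(OC)c(O[Si](C(C)C)(C(C)C)C(C)C)c(OC)c1
F2 | step 5 | allyl 4-ethoxy-2-{1-[3,5-dimethoxy-4-(triisopropylsilyloxy)phenyl]propan-2-yl}cyclohexa-1,3-dien-1-yl carbonate (racemic) | C=CCOC(=O)OC1=C(CCC(OCC)=C1)C(C)Cc1cc(OC)c(O[Si](C(C)C)(C(C)C)C(C)C)c(OC)c1
F3 | step 5 | (6S)-6-allyl-3-ethoxy-6-{(2S)-1-[3,5-dimethoxy-4-(triisopropylsilyloxy)phenyl]propan-2-yl}cyclohex-2-en-1-one | C=CC[C@@]1(CCC(OCC)=CC1=O)[C@@H](C)Cc1cc(OC)c(O[Si](C(C)C)(C(C)C)C(C)C)c(OC)c1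
F4 | step 8 | p-quinone methide of 14 (vinylogous ester retained) | C=CC[C@@]1(CCC(OCC)=CC1=O)[C@H](C)C=C2C=C(OC)C(=O)C(OC)=C2
F5 | step 8 | (6S)-6-allyl-3-ethoxy-6-[(2S)-1-(4-hydroxy-3,5-dimethoxyphenyl)-1-methoxypropan-2-yl]cyclohex-2-en-1-one (mixture at the benzylic carbon) | C=CC[C@@]1(CCC(OCC)=CC1=O)[C@H](C)C(OC)c1cc(OC)c(O)c(OC)c1
F6 | step 6 | (6R)-6-allyl-3-ethoxy-6-{(2R)-1-[3,5-dimethoxy-4-(triisopropylsilyloxy)phenyl]propan-2-yl}cyclohex-2-en-1-one | C=CC[C@]1(CCC(OCC)=CC1=O)[C@H](C)Cc1cc(OC)c(O[Si](C(C)C)(C(C)C)C(C)C)c(OC)c1
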